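All constants were drawn at random within sensible limits; the run is a simulation.

Start at the late end of a run and ask how many times the released group has been halved by then.

| flask | first end groups | second end groups | time |
|---|---|---|---|
| delta | 0.15 M | 0.255 M | 8.0 min |
| zeta | 0.25 M | 0.255 M | 8.0 min |
| alpha | 0.40 M | 0.255 M | 8.0 min |

1. [links] at the end for delta, zeta, alpha, in this order
2. how the row runs (rises, then falls / falls, then rises / hardly changes / falls all the way / rises all the way)

In each flask first end groups and second end groups join reversibly into links and released group, first end groups also attack links to give side product, and the released group leaves in a first-order step as by-product carried off. With 0.581 /min the half-life of that carrying-off is 1.19 min, so 6.71 of them fit into the run; call this the vent count, the number of half-lives of the released group in the run time.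

The bench rule says you can treat a first-order loss as over after 5 half-lives, and the vent count is more than that. The joining is quick as well: in delta, first end groups as charged halve by its forward rate alone in 2.7 s, faster than the released group leaves. So the rule lets the vent pull the joining through to the limiting reagent, and you would book links at 100 % of the first end groups charged in delta, 100 % in zeta and 63.7 % in alpha.

The rule counts no loss of links, so it can be trusted as far as that loss stays slow against the vent. Take the rate constant of that loss times first end groups as charged, over 0.581 /min: the ratio is 0.159 in delta and 0.424 in alpha, larger. Alpha also holds an excess of 36.3 % of its first end groups over the second end groups charged. Read as amounts, my caps keep rising from delta to alpha, but the ratio warns me against trusting them at the alpha end, by a margin this reckoning does not give.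

The forecast reads 0.128 M, 0.164 M, 0.146 M, rises, then falls, holding of the joining that “the slow loss of the released group pulls it forward”.

The flasks give 0.129 M, 0.165 M, 0.146 M, rises, then falls, which is 86.3 %, 66.1 % and 36.4 % of the first end groups charged.

    first end groups + second end groups ⇌ links + released group (K1 = 1.7, k1 = 61.5 /M/min)
    first end groups + links → side product (k2 = 0.616 /M/min)
    released group → by-product carried off (k3 = 0.581 /min)

Without further supply, 6.71 halvings leave 0.955 % of a portion of released group, and at 8.00 min flask delta still holds 2.82 % of the released group made, net. Take the carrying-off away and links in delta end at 55.5 % of the first end groups charged, less than 86.3 %. The vent count is the same in alpha, where 3.60 % of the released group made, net, still stands at the end, and there the run without carrying-off ends with links at 20.8 % of the first end groups charged against 36.4 %.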